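Each X that leaves the flask takes one D with it and comes out as one G, so X is the limiting reagent and G can reach 50 percent of the D charged, while Z returns from each turn unchanged. The ledger of X therefore has one open entry per flask: how much of the X has been booked to G when the time is up.

all flasks: Z 0.27 mol%

|  | D | X | J | remark | time |
|---|---|---|---|---|---|
| green | 1 M | 0.50 equiv | 0.69 mM | run made earlier |  |
| blue | 1 M | 0.50 equiv | 5.9 mM | run made earlier |  |
| summer | 1.0 M | 0.500 equiv | 0.60 mM |  | 30 h |
| dusk | 1.0 M | 0.500 equiv | 1.2 mM |  | 30 h |
| noon | 1.0 M | 0.500 equiv | 2.5 mM |  | 30 h |
| autumn | 1.0 M | 0.500 equiv | 5.0 mM |  | 30 h |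

- green (time / h: G / %): 1.00: 16; 3.00: 34; 5.00: 41; 8.00: 46; 12.0: 49; 15.0: 47
- blue (time / h: G / %): 1.33: 0; 2.00: 6; 3.00: 6; 5.00: 8; 10.0: 13; 15.0: 22

(scatter of a reading: 2 percentage points)

- the earlier runs were read with a standard deviation of 2 percentage points
- steps thought possible: Z + J <-> Q; D + X + Z -> G + Z
- a step back or a flat step of under half a point counts as no turn
- "hardly changes" means that all values lie within two and a half points (for a concentration: within two and a half percent of the largest)

* amount of G at the end, in percent of the D charged for summer, dusk, noon, autumn, in this order
* how that number moves from the first to the last of them (falls, then rises / rises all the way / rises, then falls / hardly changes / falls all the way)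

D and X fall together, one for one. This reckoning assumes a pace proportional to D, X and free Z, and on that assumption, with a steady catalyst, the share of D left divided by the share of X left starts at one and grows by the same factor in equal stretches of time. Take as the stretch the X clock, the time in which half of the X charged goes to G; the factor is then 1.50. Green's reading of 34% at 3.00 h gives a clock of 1.68 h, and blue's 22% at 15.0 h gives 18.4 h; both carry the scatter of their readings.

J ties Z up as Q, so this reckoning counts J in units of the Z charged and takes the pace of X as proportional to free Z. Green holds 0.256 and blue 2.19. The reckoning lets J, below one, remove its own share of Z, and lets free Z, above one, vary inversely with the J left over. Autumn, at 1.85, has 0.850 left over against blue's 1.19, so its X clock is 13.2 h. The run lasts 2.27 clocks, which books 37.6% as G. Summer, at 0.222, has a clock of 1.61 h, and dusk, at 0.444, one of 2.25 h, so both close at the cap. Noon, with J and Z nearly equal, fits neither shortcut and is placed between the cap and autumn.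

The forecast gives 50%, 49.9%, 48% and 35%, falls all the way, saying “G stays flat near the cap, then falls”, and its last point lies below the 37.6% reckoned here.

The flasks give 50.0%, 50.0%, 49.0% and 37.7%, so G falls all the way.

    Z + J ⇌ Q, settled at all times (K = 3600 /M)
    D + X + Z → G + Z, rate k2*[D]*[X]*[Z]/(1 + ([D]/sat2)) (0.720 M, k = 8.00 /M²/min)

From summer to autumn G falls by 12 percentage points, and with the tying up of Z by J as Q taken away the change is 0 points. In autumn that tying up acts together with the end of the run at 30 h: lifting either one gives 50.0%. At 30.0 h autumn's free Z stands at 9.78% of its charge, with D at 62.3% and X at 24.6%. Their ratio of 2.53 stands beside the 2.51 given by the clock of 13.2 h, but autumn's factor is not steady: the ratio grows by 1.55 up to 15.0 h and by 1.63 from there to 30.0 h. Summer's clock, reckoned at 1.61 h, appears in that flask as 1.71 h, the time by which half of the turnover to G is done.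

The readings were computed with constants of no real substance; noise was put on by code.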